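**Plan**

- **Cuts.** First the protecting group on the C3 oxygen is removed. Ring C is then cut at C4–C4a and O1–C2, which gives 2,4-diprenylphloroglucinol (ring A complete) and a 2-alkoxy aroylacetate (C2, C3, C4, ring B and its fused pyran). Finally the C2–C3 bond of that keto ester is cut, giving a chromene-7-carboxylic acid derivative and protected ethyl glycolate.
- **Enabling feature.** Ring A is symmetric about the axis through C7 and C4a, so O1 matches the C5 oxygen and the C8 prenyl matches the C6 prenyl. The phenol partner therefore has a single unsubstituted carbon (the future C4a) between two interchangeable hydroxyls, and only one flavone can form.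
- **Forward order.** Ring A is finished first by double C-prenylation of an ester-blocked phloroglucinol and removal of the blocking group. The dimethylpyran on ring B is made from umbelliferone, which fixes its orientation. Ring C closes last in one thermal operation, and deprotection ends the route.
- **Stereochemistry.** The target has no stereocentre and no alkene geometry to control (the chromene alkene is cis by ring constraint). The one stereocentre met on the way, the α-carbon of the keto ester, is racemic and becomes sp2 C3.

Key step: step 8

Assumption: the α-alkoxy keto ester is handled as its racemic keto–enol mixture, which is immaterial because the centre is lost on ring closure. Flavone numbering is used for atoms of the target.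

**Step 1**
Reactants: 1 methyl 2,4,6-trihydroxybenzoate; 2 prenyl bromide (1-bromo-3-methylbut-2-ene, 2.1 equiv)
Product: 3 methyl 2,4,6-trihydroxy-3,5-bis(3-methylbut-2-enyl)benzoate
Conditions: KOH (2.2 equiv), H2O, 0 °C → rt, Ar
Reagents that add atoms: none
Why: Base-mediated C-alkylation of a phloroglucinol phenoxide with an allylic bromide in water, the method used to diprenylate acylphloroglucinols: hydrogen bonding to the phenoxide oxygens steers the soft electrophile to the two free ring carbons, while the ester occupies the third carbon and tempers the ring against a further, dearomatising alkylation.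

**Step 2**
Reactants: 3 methyl 2,4,6-trihydroxy-3,5-bis(3-methylbut-2-enyl)benzoate
Product: 5 2,4-diprenylphloroglucinol [2,4-bis(3-methylbut-2-enyl)benzene-1,3,5-triol], via 2,4,6-trihydroxy-3,5-diprenylbenzoic acid 4 (not isolated)
Conditions: KOH (aq, degassed), MeOH, 90–100 °C (sealed tube), Ar; then 1 M HCl, 0 °C, to pH 5
Reagents that add atoms: none
Why: Alkaline saponification followed by protodecarboxylation of a polyhydroxybenzoate, the usual way to strip a carboxylate blocking group from alkenyl-substituted resorcylates: ipso-protonation is easy because three oxygens activate that carbon, and hot base, unlike acid, leaves the ortho-prenyl phenol units uncyclised.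

**Step 3**
Reactants: 6 umbelliferone (7-hydroxycoumarin)
Product: 8 2,2-dimethyl-2H-chromen-7-ol, via Z-allylic diol 7 (not isolated)
Conditions: MeMgBr (5 equiv), THF, 0 °C → reflux; sat. aq NH4Cl; then pyridinium p-toluenesulfonate (5 mol %), toluene, 60 °C
Reagents that add atoms: methylmagnesium bromide, C[Mg]Br
Why: Double 1,2-addition of a methyl Grignard reagent to the coumarin lactone (one further equivalent is consumed by the phenol, as in the classical conversion of free hydroxy-benzopyranones into gem-dimethylpyrans) gives the Z-allylic tertiary alcohol 7, which cyclodehydrates under mild acid through its stabilised allyl cation, so that the positions of ring oxygen, alkene and 7-OH are inherited from 6 without any regiochemical choice.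

**Step 4**
Reactants: 8 2,2-dimethyl-2H-chromen-7-ol
Product: 9 2,2-dimethyl-2H-chromen-7-yl trifluoromethanesulfonate
Conditions: PhNTf2 (1.1 equiv), Et3N, CH2Cl2, 0 °C → rt
Reagents that add atoms: N-phenylbis(trifluoromethanesulfonimide), O=S(=O)(N(c1ccccc1)S(=O)(=O)C(F)(F)F)C(F)(F)F
Why: Phenol triflation with the mild triflyl-transfer reagent N-phenyltriflimide, chosen because it liberates no strong acid that could protonate the electron-rich chromene alkene.

**Step 5**
Reactants: 9 2,2-dimethyl-2H-chromen-7-yl trifluoromethanesulfonate
Product: 10 N-methoxy-N,2,2-trimethyl-2H-chromene-7-carboxamide (Weinreb amide)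
Conditions: CO (1 atm), MeONHMe·HCl (1.5 equiv), Pd(OAc)2 (3 mol %), Xantphos (4 mol %), Na2CO3 (3 equiv), toluene, 80–100 °C
Reagents that add atoms: carbon monoxide, [C-]#[O+]; N,O-dimethylhydroxylamine hydrochloride, CNOC.Cl
Why: Palladium-catalysed aminocarbonylation of an aryl triflate (oxidative addition to zerovalent palladium, CO insertion, aminolysis of the aroylpalladium species), a standard one-step entry to Weinreb amides in which CO capture is much faster than any Heck-type reaction at the hindered cis-disubstituted chromene alkene.

**Step 6**
Reactants: 11 ethyl glycolate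
Product: 12 ethyl 2-(methoxymethoxy)acetate
Conditions: MOMCl (1.3 equiv), i-Pr2NEt (1.5 equiv), CH2Cl2, 0 °C → rt
Reagents that add atoms: chloromethyl methyl ether (MOMCl), COCCl
Why: Standard acetal protection of a primary alcohol by alkylation with chloromethyl methyl ether under a hindered amine base, which does not touch the ester.

**Step 7**
Reactants: 12 ethyl 2-(methoxymethoxy)acetate (1.6 equiv); 10 N-methoxy-N,2,2-trimethyl-2H-chromene-7-carboxamide
Product: 14 ethyl 3-(2,2-dimethyl-2H-chromen-7-yl)-2-(methoxymethoxy)-3-oxopropanoate (racemic), via lithium enolate 13 (not isolated)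
Conditions: LiN(i-Pr)2 (LDA, 1.5 equiv), THF, −78 °C; then 10, −78 → −20 °C; sat. aq NH4Cl
Reagents that add atoms: none
Why: Crossed Claisen-type acylation of an ester enolate by a Weinreb amide: the chelated tetrahedral adduct survives until the quench, which prevents over-addition and proton transfer from the acidic product, and the new stereocentre is formed racemic and is of no consequence.

**Step 8**
Reactants: 5 2,4-diprenylphloroglucinol; 14 ethyl 3-(2,2-dimethyl-2H-chromen-7-yl)-2-(methoxymethoxy)-3-oxopropanoate (1.3 equiv)
Product: 17 3-O-methoxymethyl derivative of the target, via aroylketene 15 (not isolated), via C-acyl 1,3-diketone 16 (not isolated)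
Conditions: neat melt, Ar stream, 220–240 °C (microwave or metal bath), 10–20 min, EtOH and H2O swept off
Reagents that add atoms: none
Why: Mentzer pyrone synthesis (the acid-free thermal counterpart of the Simonis chromone synthesis): the enol form of 14 expels ethanol to give aroylketene 15, and the only unsubstituted ring carbon of 5, activated by three oxygens, attacks the ketene carbon to form C4–C4a and give diketone 16, while any aryl ester arising from O-capture reverts to ketene and phenol at this temperature. A phenol flanking the new acyl group then adds to the aroyl carbonyl in a 6-exo-trig closure that forms O1–C2, and loss of water from the hemiketal gives the aromatic 4-pyranone ring C, which drives the whole sequence forward. The closest known reactions are the neat or microwave-heated condensations of phloroglucinol and its C-alkyl derivatives with ethyl aroylacetates and 2-substituted acylacetates, which give 5,7-dihydroxyflavones and 2,3-disubstituted chromones. Site selectivity is fixed by the substrate, because 5 has a mirror plane through its free carbon and the opposite C–OH, so there is one carbon to acylate and the two hydroxyls next to it lead to the same 6,8-diprenyl product. The selectivity that has to be won is chromone against 4-arylcoumarin, and it is secured by leaving out any acid: the ketone is never activated for Pechmann-type attack by the ring carbon, whereas the ester carbon reaches that carbon as a ketene. No stereocentre is created (the racemic α-carbon of 14 becomes sp2 C3), the C3 oxygen is carried in so that no oxidant ever meets the three alkenes, and the short heating stays within the temperature range in which ortho-prenylphenols and 2,2-dimethylchromenes are themselves prepared by thermal rearrangement.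

**Step 9**
Reactants: 17 3-O-methoxymethyl derivative of the target
Product: 18 target
Conditions: aq HCl (3 M, few equiv), MeOH, 0 °C → rt, stopped at full conversion
Reagents that add atoms: none
Why: Acid-catalysed transacetalisation of the MOM group to methanol: the 3-O-acetal of a flavonol releases a stabilised enol-type leaving group and is cleaved by dilute methanolic acid at or below room temperature, conditions under which MOM groups are routinely taken off prenylated flavonoids and chalcones without chroman formation.

**Compound list**

1 | methyl 2,4,6-trihydroxybenzoate | COC(=O)c1c(O)cc(O)cc1O | starting material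
2 | prenyl bromide (1-bromo-3-methylbut-2-ene) | CC(C)=CCBr | starting material
3 | methyl 2,4,6-trihydroxy-3,5-bis(3-methylbut-2-enyl)benzoate | COC(=O)c1c(O)c(CC=C(C)C)c(O)c(CC=C(C)C)c1O | intermediate
4 | 2,4,6-trihydroxy-3,5-bis(3-methylbut-2-enyl)benzoic acid (present as its potassium salt, not isolated) | OC(=O)c1c(O)c(CC=C(C)C)c(O)c(CC=C(C)C)c1O | intermediate
5 | 2,4-diprenylphloroglucinol, 2,4-bis(3-methylbut-2-enyl)benzene-1,3,5-triol | CC(C)=CCc1c(O)cc(O)c(CC=C(C)C)c1O | intermediate
6 | umbelliferone (7-hydroxycoumarin) | O=c1ccc2ccc(O)cc2o1 | starting material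
7 | 4-[(Z)-3-hydroxy-3-methylbut-1-enyl]benzene-1,3-diol (not isolated) | CC(C)(O)/C=C\c1ccc(O)cc1O | intermediate
8 | 2,2-dimethyl-2H-chromen-7-ol | CC1(C)C=Cc2ccc(O)cc2O1 | intermediate
9 | 2,2-dimethyl-2H-chromen-7-yl trifluoromethanesulfonate | CC1(C)C=Cc2ccc(OS(=O)(=O)C(F)(F)F)cc2O1 | intermediate
10 | N-methoxy-N,2,2-trimethyl-2H-chromene-7-carboxamide | CON(C)C(=O)c1ccc2c(c1)OC(C)(C)C=C2 | intermediate
11 | ethyl glycolate | CCOC(=O)CO | starting material
12 | ethyl 2-(methoxymethoxy)acetate | CCOC(=O)COCOC | intermediate
13 | lithium enolate of 12, chelated geometry with OLi cis to the methoxymethoxy group (not isolated) | CCO/C([O-])=C/OCOC.[Li+] | intermediate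
14 | ethyl 3-(2,2-dimethyl-2H-chromen-7-yl)-2-(methoxymethoxy)-3-oxopropanoate (racemic, enolisable) | CCOC(=O)C(OCOC)C(=O)c1ccc2c(c1)OC(C)(C)C=C2 | intermediate
15 | 3-(2,2-dimethyl-2H-chromen-7-yl)-2-(methoxymethoxy)-3-oxoprop-1-en-1-one, the aroylketene (not isolated) | COCOC(=C=O)C(=O)c1ccc2c(c1)OC(C)(C)C=C2 | intermediate
16 | 1-(2,2-dimethyl-2H-chromen-7-yl)-2-(methoxymethoxy)-3-[2,4,6-trihydroxy-3,5-bis(3-methylbut-2-enyl)phenyl]propane-1,3-dione (racemic, not isolated) | CC(C)=CCc1c(O)c(CC=C(C)C)c(O)c(C(=O)C(OCOC)C(=O)c2ccc3c(c2)OC(C)(C)C=C3)c1O | intermediate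
17 | 3-O-methoxymethyl derivative of the target | CC(C)=CCc1c(O)c(CC=C(C)C)c2oc(-c3ccc4c(c3)OC(C)(C)C=C4)c(OCOC)c(=O)c2c1O | intermediate
18 | target | CC(C)=CCc1c(O)c(CC=C(C)C)c2oc(-c3ccc4c(c3)OC(C)(C)C=C4)c(O)c(=O)c2c1O | target

**Step count**

Total step count: 9.
Longest linear sequence: 6 steps (steps 3, 4, 5, 7, 8 and 9, from umbelliferone 6).

**Steps most likely to fail**

**1. Step 8.**

Several processes may compete with the annulation at the temperature it needs:
- erosion of the acetal by the hot phenols;
- phenol-promoted ring closure of a prenyl group onto a neighbouring hydroxyl;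
- stalling at the O-acylated stage;
- hydrolysis and decarboxylation of the keto ester by the water that is released.

The fallback builds the flavonol by the Algar–Flynn–Oyamada route. It sets out from 10 and 2 and comes back at 18. Amide 10 is reduced with i-Bu2AlH (THF, −78 °C) to 2,2-dimethyl-2H-chromene-7-carbaldehyde F1. Purchased 2,4,6-trihydroxyacetophenone is C-prenylated twice with 2 (KOH, H2O, 0 °C) to 1-[2,4,6-trihydroxy-3,5-bis(3-methylbut-2-enyl)phenyl]ethanone F2.

MOMCl and i-Pr2NEt then cap two of the three hydroxyls. The last one is held back by its hydrogen bond to the ketone, which gives 1-[2-hydroxy-4,6-bis(methoxymethoxy)-3,5-bis(3-methylbut-2-enyl)phenyl]ethanone F3. Claisen–Schmidt condensation of this ketone with the aldehyde (KOH, EtOH, rt) gives (E)-3-(2,2-dimethyl-2H-chromen-7-yl)-1-[2-hydroxy-4,6-bis(methoxymethoxy)-3,5-bis(3-methylbut-2-enyl)phenyl]prop-2-en-1-one F4.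

Alkaline H2O2 (NaOH, MeOH, 0 °C → rt) is a nucleophilic oxidant that attacks only the enone and spares the three electron-rich alkenes. It converts the chalcone into the 5,7-bis-O-methoxymethyl derivative of the target, F5. Dilute methanolic HCl, as in step 9, then gives 18.

**2. Step 1.**

O-alkylation, incomplete second alkylation and a third, dearomatising alkylation at an already substituted carbon may all compete with clean double C-alkylation.

The fallback replaces phenoxide alkylation by directed ortho-lithiation. It sets out from 2 and comes back at 5, and it also bypasses step 2. Purchased phloroglucinol is converted with MOMCl and NaH (DMF) into 1,3,5-tris(methoxymethoxy)benzene F6. n-BuLi (THF, 0 °C) lithiates between two acetal oxygens, and 2 alkylates the aryllithium to give 1,3,5-tris(methoxymethoxy)-2-(3-methylbut-2-enyl)benzene F7.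

A second round of the same lithiation and alkylation, at one of the two equivalent remaining positions, gives 1,3,5-tris(methoxymethoxy)-2,4-bis(3-methylbut-2-enyl)benzene F8. Dilute methanolic HCl at room temperature then releases 5.

**3. Step 9.**

Acid-promoted addition of the 5-OH or 7-OH to a neighbouring prenyl alkene, or protonation of the chromene alkene, may run at a rate comparable with acetal cleavage.

The fallback changes the C3 oxygen protection from an acid-labile acetal to a fluoride-labile silyl ether. It sets out from 11, uses 10 and 5, and comes back at 18. Ester 11 is silylated (TBSCl, imidazole, DMF) to ethyl 2-(tert-butyldimethylsilyloxy)acetate F9. Its lithium enolate is acylated with 10 as in step 7 to give ethyl 2-(tert-butyldimethylsilyloxy)-3-(2,2-dimethyl-2H-chromen-7-yl)-3-oxopropanoate F10.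

Heating this keto ester with 5 as in step 8 gives the 3-O-(tert-butyldimethylsilyl) derivative of the target, F11. Any silyl transfer to a phenol during the melt is harmless, because Bu4NF buffered with AcOH (THF, 0 °C) removes all silyl groups and gives 18 without acid.

**Further compounds**

F1 | step 8 | 2,2-dimethyl-2H-chromene-7-carbaldehyde | O=Cc1ccc2c(c1)OC(C)(C)C=C2
F2 | step 8 | 1-[2,4,6-trihydroxy-3,5-bis(3-methylbut-2-enyl)phenyl]ethanone | CC(=O)c1c(O)c(CC=C(C)C)c(O)c(CC=C(C)C)c1O
F3 | step 8 | 1-[2-hydroxy-4,6-bis(methoxymethoxy)-3,5-bis(3-methylbut-2-enyl)phenyl]ethanone | CC(=O)c1c(O)c(CC=C(C)C)c(OCOC)c(CC=C(C)C)c1OCOC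
F4 | step 8 | (E)-3-(2,2-dimethyl-2H-chromen-7-yl)-1-[2-hydroxy-4,6-bis(methoxymethoxy)-3,5-bis(3-methylbut-2-enyl)phenyl]prop-2-en-1-one | COCOc1c(CC=C(C)C)c(O)c(C(=O)/C=C/c2ccc3c(c2)OC(C)(C)C=C3)c(OCOC)c1CC=C(C)C
F5 | step 8 | 5,7-bis-O-methoxymethyl derivative of the target | CC(C)=CCc1c(OCOC)c(CC=C(C)C)c2oc(-c3ccc4c(c3)OC(C)(C)C=C4)c(O)c(=O)c2c1OCOC
F6 | step 1 | 1,3,5-tris(methoxymethoxy)benzene | COCOc1cc(OCOC)cc(OCOC)c1
F7 | step 1 | 1,3,5-tris(methoxymethoxy)-2-(3-methylbut-2-enyl)benzene | COCOc1cc(OCOC)c(CC=C(C)C)c(OCOC)c1
F8 | step 1 | 1,3,5-tris(methoxymethoxy)-2,4-bis(3-methylbut-2-enyl)benzene | COCOc1cc(OCOC)c(CC=C(C)C)c(OCOC)c1CC=C(C)C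
F9 | step 9 | ethyl 2-(tert-butyldimethylsilyloxy)acetate | CCOC(=O)CO[Si](C)(C)C(C)(C)C
F10 | step 9 | ethyl 2-(tert-butyldimethylsilyloxy)-3-(2,2-dimethyl-2H-chromen-7-yl)-3-oxopropanoate (racemic) | CCOC(=O)C(O[Si](C)(C)C(C)(C)C)C(=O)c1ccc2c(c1)OC(C)(C)C=C2
F11 | step 9 | 3-O-(tert-butyldimethylsilyl) derivative of the target | CC(C)=CCc1c(O)c(CC=C(C)C)c2oc(-c3ccc4c(c3)OC(C)(C)C=C4)c(O[Si](C)(C)C(C)(C)C)c(=O)c2c1O
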